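Two questions stand on this flask, and I take the second first.

L 0.68 M; Z 1.20 equiv; time 30 h; volume of the second phase over the first 0.50

- how much L.J and X together there is at 30 h, in percent of the L charged
- part of the L charged that has reacted at 30 h

- amounts and yields of L.J count X too
- a doubled species enters its step squared and goes two at a time
- in the second phase: Z, X; everything else is in the first
- charges count per volume of the first phase; a concentration in a rate is the amount of a species over the volume of its own phase; every rate counts per litre of the first phase
- what has gone from L into another species counts as reacted, even if it can come back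
- run time (flask): 30 h

    J ⇌ Z, rate k1*([J] - [Z]/K1) per volume of the first phase (K1 = 0.859, k1 = 6.22 × 10⁻⁵ s⁻¹)
    L + J → L.J (k2 = 3.87 × 10⁻⁴ L mol⁻¹ s⁻¹)
    L.J ⇌ X, rate k3*([L.J] - [X]/K3) per volume of the first phase (K3 = 7.02, k3 = 4.54 × 10⁻⁵ s⁻¹)
    L.J → Q (k4 = 1.80 × 10⁻⁵ s⁻¹)
    2 J → J2 (k5 = 2.08 × 10⁻⁵ L mol⁻¹ s⁻¹)
    L ⇌ G (K6 = 0.589, k6 = 3.34 × 10⁻⁴ s⁻¹)

With L at its charge, J has a half-life of 0.73 h in the step to L.J, far shorter than the 30 h of the run, and Z is charged at 1.20 equiv, so I take L as the limiting reagent and put cv near 100 percent. Then y is that charge minus what L.J and X have lost to Q, and I reckon this loss.

The step to Q acts on L.J in the first phase, not on X. At partition equilibrium the first phase would hold a share 22.2% of the product, so the product would fall at 0.0144 h⁻¹, and y would read 65.0%. That is my first number.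

Its weak link is the equilibrium itself. X returns at 0.0466 h⁻¹, slower than the step to Q at 0.065 h⁻¹, so the two phases don't keep pace. Solving the pair approximately gives two stages. Fresh L.J first loses a share 23.6%, the rate constant to Q over the sum of that constant, the transfer coefficient and the return rate. After that comes the leak constant, the first-order rate at which L.J and X together fall, which is the constant to Q times the return rate over that same sum: 0.0110 h⁻¹. Taking the whole charge as L.J from the start, I get y = 55.0%, and I commit to that estimate.

The forecast gives 58% and 97.5%, saying “most of the product hides as X”.

The flask gives y = 57.2% and cv = 97.2%, so my y reads 2.2 percentage points low. Of that y, X holds 46.0%. Carried a further 30 h from the flask's own y, the leak constant gives 41.1%, and the flask reads 42.4% at 60.0 h.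

The neighbour flask with the same charges is read at 3.0 d, and the leak constant, carried on from the first flask's y at 30 h, gives 36.0% there. Its computed y is 37.2%.

Its constants are those of an exercise; the run is a simulation.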